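In the closed runs the isomer at 8.00 h held still, at 31.9% in west, 31.8% in south-east and 32.0% in north, while target climbed from 21.5% to 28.5% and 29.1%. So I treated isomer and uncatalysed product as a steady background, and took R, target over those two (a selectivity factor), as following [free catalyst].

| setting | west | north-east | south-east | north | eta | beta | zeta | theta |
|---|---|---|---|---|---|---|---|---|
| substrate | 20 mM | 20 mM | 20 mM | 40 mM | 20 mM (fed, over 8.00 h) | 20 mM | 20 mM | 20 mM |
| free catalyst | 3 mol% | 4.2 mol% | 6.6 mol% | 3 mol% | 3 mol% | 3 mol% | 3 mol% | 3 mol% |
| remark | run made earlier | run made earlier | run made earlier | run made earlier | a stirred flask in which substrate is dosed at a steady rate over 8.00 h without added volume, worked up at 8.0 h | one stirred flow tank at steady state, fed with the mixture as stated, mean residence time 8.0 h | everything together in a closed stirred flask, run for 8.0 h | one stirred flow tank at steady state, fed with the mixture as stated, mean residence time 80.0 h |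
| time |  |  |  |  | 8.0 h |  | 8.0 h |  |

| run | time / h | target / % | isomer of the product / % | uncatalysed product / % |
|---|---|---|---|---|
| west | 0.417 | 1.8 | 2.4 | 0.3 |
| west | 1.33 | 7.1 | 7.7 | 1.0 |
| west | 2.50 | 11.4 | 12.7 | 0.4 |
| west | 3.00 | 13.3 | 15.2 | 1.2 |
| west | 5.00 | 17.7 | 22.8 | 2.4 |
| west | 6.00 | 18.5 | 25.5 | 2.3 |
| west | 8.00 | 21.5 | 31.9 | 3.5 |
| north-east | 1.00 | 7.3 | 6.0 | 1.0 |
| north-east | 2.50 | 14.7 | 12.1 | 1.0 |
| north-east | 3.00 | 15.8 | 15.4 | 0.7 |
| north-east | 5.00 | 21.0 | 23.0 | 2.1 |
| north-east | 6.00 | 22.0 | 26.6 | 1.4 |
| north-east | 8.00 | 25.3 | 31.5 | 3.0 |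
| south-east | 0.667 | 7.6 | 5.1 | 0 |
| south-east | 1.00 | 10.9 | 6.1 | 0.3 |
| south-east | 1.33 | 12.6 | 7.2 | 0 |
| south-east | 2.50 | 17.9 | 12.9 | 0.4 |
| south-east | 3.00 | 20.0 | 15.5 | 1.1 |
| south-east | 5.00 | 25.7 | 23.0 | 2.8 |
| south-east | 8.00 | 28.5 | 31.8 | 2.7 |
| north | 0.667 | 7.1 | 3.4 | 0.7 |
| north | 1.33 | 12.5 | 6.9 | 1.0 |
| north | 2.50 | 18.0 | 12.5 | 1.2 |
| north | 4.00 | 22.3 | 19.1 | 1.3 |
| north | 8.00 | 29.1 | 32.0 | 2.3 |

(standard deviation of a reading: 0.5 percentage points)

- the stated concentrations are those of everything mixed, before any reaction; amounts are the same in each set-up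
- the feed brings no volume worth counting
- the earlier runs were made in a closed, stirred flask

1. the set-up with the highest share of target in all that became target or isomer of the product or uncatalysed product, at the outlet or at the end ("none" if the first two lie within 2 percentage points) (eta / beta / zeta / theta / none)
2. share of target in all that became target or isomer of the product or uncatalysed product, at the outlet or at the end, eta
3. share of target in all that became target or isomer of the product or uncatalysed product, at the outlet or at the end, beta
4. share of target in all that became target or isomer of the product or uncatalysed product, at the outlet or at the end, zeta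
5. share of target in all that became target or isomer of the product or uncatalysed product, at the outlet or at the end, theta

Zeta repeats west, where R read 0.607, a share of 37.8%. The other flasks differ in the catalyst their substrate meets. With a second-order loss of 0.35 per mM per h, I got 1.68 for N, the holding time over the first half-life of free catalyst. By my reckoning, [free catalyst] averaged over zeta is 58.7% of its charge, but the balance of feed against loss puts the beta tank, at the same N, at 52.9%, which is less. Scaling R by that gave beta 0.548, a share of 35.4%. For theta, at N of 16.8, I reckoned 21.6% of the charge, so R of 0.224 and a share of 18.3%. Eta shows where one number fails: it has zeta's N, yet its substrate arrives over 8.00 h, so N does not place it.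

The forecast, on “Target rate falls off faster at higher catalyst, which suggests second-order catalyst loss”, gave 32% for eta, 38% for zeta, and for the tanks 33% and 17%, lower than my 35.4% and 18.3%. It named zeta.

The flask gives 34.7% for eta, 33.6% for beta, 37.5% for zeta and 21.0% for theta, so zeta leads eta by 2.8 percentage points, more than the margin.

    target + free catalyst ⇌ isomer of the product + free catalyst, rate k1*[free catalyst]*[target] forward; the back reaction follows from the equilibrium constant (K = 3.10, k = 1.02 /M/min)
    substrate → uncatalysed product (k = 8.50 × 10⁻⁵ /min)
    substrate + free catalyst ⇌ target + free catalyst, rate k3*[substrate]*[free catalyst] forward; the back reaction follows from the equilibrium constant (K = 6.70, k = 1.74 /M/min)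
    isomer of the product ⇌ substrate (k = 4.74 × 10⁻⁵ /min)
    2 free catalyst → spent catalyst (k = 2.10 /M/min)

Carried to beta, N of 1.68 gave 35.4% against 33.6%, and carried to theta, N of 16.8 gave 18.3% against 21.0%. In zeta, the first half-life of free catalyst by its pairwise loss alone, at the charged amount, is 6.61 h, shorter than the 8.0 h of that flask, and their ratio, N with the true constant, is 1.21.

(The readings were generated by integration with made-up constants, noise included.)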